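**Plan**

1. Numbering: ring A = C1, C2, C3, C4, C5, C10 and ring B = C5, C6, C7, C8, C9, C10 (C3 carries the ester, C4 and C5 the methyl groups; side-chain atoms are primed). The retrosynthesis cuts the C3–O ester bond, then the C7–O bond, then ring A at C1–C10 and C4–C5 in one [4+2] step.
2. Enabling feature: ring A is a cyclohexene with oxygen on C3 that shares its C5–C10 edge with ring B, which has oxygen on C8 next to C9. This maps onto a 2-silyloxydiene (C1=C2–C3(OSi)=C4–CH3) adding to the methyl-bearing C5=C10 double bond of 2-methoxy-5-methylbenzoquinone, whose carbonyls at C9 and C6 are removable activators.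
3. Forward: ring B arrives as the quinone and ring A is closed onto it. The C9 oxygen leaves through an enol triflate (giving C9=C10), the silyl enol ether becomes the C1=C2 enone, and the C6 oxygen leaves by reduction, Stork–Danheiser transposition and hydrogenation of C6=C7.
4. Stereochemistry: C5 comes from a chiral titanium catalyst. C4 (kinetic protonation), C3 (hydride delivery) and C7 (enolate oxidation) are each set on the face opposite to the angular C5 methyl. C6' comes from (R)-2-hydroxy-2-methylbutanoic acid, and both side-chain double bonds are made E by a vinylogous Horner–Wadsworth–Emmons reaction.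
5. The dienoic acid is attached at C3 before C7 is oxidised, and one desilylation ends the route.

Key step: step 2

**Remarks**

- (R)-2-Hydroxy-2-methylbutanoic acid is taken as a commercial compound.
- The (S)-binaphtholate is assumed to leave open the quinone face that gives (R) at C5; if the sense proves opposite, the (R)-ligand is used and nothing else changes.
- The endo cycloaddition is expected to place the C4 methyl anti to the C5 methyl, so C4 is deliberately reset in step 6, and whichever C4 epimer the cycloaddition gives converges there.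

**Route**

Step 1
Reactants: 1 pent-1-en-3-one
Product: 2 (Z)-triisopropyl(penta-1,3-dien-3-yloxy)silane
Conditions: i-Pr3SiOTf, Et3N, CH2Cl2, 0 °C
Reagents that add atoms: triisopropylsilyl trifluoromethanesulfonate, CC(C)[Si](OS(=O)(=O)C(F)(F)F)(C(C)C)C(C)C
Why: Soft enolisation of the ethyl ketone with a silyl triflate and an amine (silyl enol ether formation) should give the favoured (Z)-2-silyloxydiene and leave the vinyl group untouched.

Step 2
Reactants: 2 (Z)-triisopropyl(penta-1,3-dien-3-yloxy)silane; 3 2-methoxy-5-methylcyclohexa-2,5-diene-1,4-dione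
Product: 4 (4aR,5S,8aS)-2-methoxy-4a,5-dimethyl-6-[(triisopropylsilyl)oxy]-4a,5,8,8a-tetrahydronaphthalene-1,4-dione
Conditions: TiCl2[(S)-1,1'-binaphthalene-2,2'-diolate] (20 mol %, from TiCl2(Oi-Pr)2 and (S)-1,1'-bi-2-naphthol, 4 Å molecular sieves), CH2Cl2, −40 to −20 °C
Reagents that add atoms: none
Why: A concerted, asynchronous normal-electron-demand Diels–Alder reaction: the HOMO of the 2-silyloxydiene adds suprafacially across the C5=C10 double bond of the quinone, whose LUMO is lowered by bidentate binding of titanium to the C9 carbonyl oxygen and the neighbouring methoxy oxygen. The closest known reaction types are the Lewis-acid-promoted Diels–Alder reactions of 2-methoxy-5-methylbenzoquinone at its methyl-bearing double bond and the titanium binaphtholate-catalysed enantioselective Diels–Alder reactions of chelating 2-methoxyquinones. Ring A, the only ring formed, is closed as a six-membered carbocycle in the [4π+2π] mode through an endo transition state, which gives the cis ring fusion. C5 (quaternary) is set by the quinone face left open by the binaphtholate; C10–H follows from suprafacial addition and lies cis to the C5 methyl (this centre is removed in step 3); the endo rule places the C4 methyl of the (Z)-diene anti to the C5 methyl, a centre that is reset in step 6. The step needs site selectivity (the methoxy group deactivates its own double bond as a vinylogous ester, so the methyl-bearing one reacts), regioselectivity (C4, the diene terminus next to the silyloxy carbon, has the largest HOMO coefficient and bonds to C5, the carbon β to the chelated C9 carbonyl) and face selectivity (ligand control). A monodentate acid would bind the more basic C6 carbonyl and reverse the regiochemistry, which is why a chelating catalyst is chosen.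

Step 3
Reactants: 4 (4aR,5S,8aS)-2-methoxy-4a,5-dimethyl-6-[(triisopropylsilyl)oxy]-4a,5,8,8a-tetrahydronaphthalene-1,4-dione
Product: 6 (8S,8aR)-3-methoxy-8,8a-dimethyl-1-oxo-7-[(triisopropylsilyl)oxy]-1,5,8,8a-tetrahydronaphthalen-4-yl trifluoromethanesulfonate, via potassium enolate 5 (not isolated)
Conditions: KN(SiMe3)2, THF, −78 °C; then PhNTf2, −78 to 0 °C
Reagents that add atoms: N-phenylbis(trifluoromethanesulfonimide), O=S(=O)(N(c1ccccc1)S(=O)(=O)C(F)(F)F)C(F)(F)F
Why: The C9 ketone has a single α-hydrogen (C10–H), so enolisation is regiospecific and O-sulfonylation gives the enol triflate (enol triflate formation), which removes the C10 stereocentre that the target does not need.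

Step 4
Reactants: 6 (8S,8aR)-3-methoxy-8,8a-dimethyl-1-oxo-7-[(triisopropylsilyl)oxy]-1,5,8,8a-tetrahydronaphthalen-4-yl trifluoromethanesulfonate
Product: 7 (8S,8aR)-3-methoxy-8,8a-dimethyl-7-[(triisopropylsilyl)oxy]-8,8a-dihydronaphthalen-1(5H)-one
Conditions: Pd(OAc)2 (5 mol %), PPh3, HCO2H, Et3N, DMF, 60 °C
Reagents that add atoms: none
Why: Zerovalent palladium inserts into the vinyl C–OTf bond and formate delivers hydride (palladium-catalysed hydrogenolysis of an enol triflate), which deletes the helper oxygen at C9 and leaves the C9=C10 double bond of the target.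

Step 5
Reactants: 7 (8S,8aR)-3-methoxy-8,8a-dimethyl-7-[(triisopropylsilyl)oxy]-8,8a-dihydronaphthalen-1(5H)-one
Product: 8 (8S,8aR)-3-methoxy-8,8a-dimethyl-8,8a-dihydronaphthalene-1,7-dione
Conditions: Pd(OAc)2 (1.1 equiv), MeCN–DMSO, 40 °C
Reagents that add atoms: none
Why: Saegusa–Ito oxidation: the divalent palladium enolate formed at C2 can only lose a β-hydrogen from C1, so the C1=C2 enone results and C5 is not touched.

Step 6
Reactants: 8 (8S,8aR)-3-methoxy-8,8a-dimethyl-8,8a-dihydronaphthalene-1,7-dione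
Product: 10 (8R,8aR)-3-methoxy-8,8a-dimethyl-8,8a-dihydronaphthalene-1,7-dione, via lithium enolate 9 (not isolated)
Conditions: LiN(i-Pr)2, THF, −78 °C; then AcOH in THF, −78 °C
Reagents that add atoms: none
Why: C4–H is the only acidic hydrogen of 8, and the flat cross-conjugated enolate should be protonated on the face opposite to the angular C5 methyl (kinetic protonation of an enolate), which turns the C4 methyl cis to the C5 methyl.

Step 7
Reactants: 10 (8R,8aR)-3-methoxy-8,8a-dimethyl-8,8a-dihydronaphthalene-1,7-dione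
Product: 12 (4aR,5R,6S)-6-hydroxy-4a,5-dimethyl-5,6-dihydronaphthalen-2(4aH)-one, via allylic diol 11 (not isolated)
Conditions: i-Bu2AlH (3 equiv), CH2Cl2, −78 °C; then 1 M HCl, THF, 0 °C
Reagents that add atoms: water, O
Why: Hydride should attack the C3 carbonyl from the face opposite to both methyl groups (1,2-reduction of an enone), giving the C3 alcohol cis to them, and it also reduces the C6 vinylogous-ester carbonyl; mild acid then ionises the C6 carbinol and hydrolyses the enol ether (Stork–Danheiser transposition), which places the ring B carbonyl on C8 and leaves C6=C7.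

Step 8
Reactants: 12 (4aR,5R,6S)-6-hydroxy-4a,5-dimethyl-5,6-dihydronaphthalen-2(4aH)-one
Product: 13 (4aR,5R,6S)-6-hydroxy-4a,5-dimethyl-4,4a,5,6-tetrahydronaphthalen-2(3H)-one
Conditions: H2 (1 atm), RhCl(PPh3)3 (10 mol %), benzene–EtOH, rt
Reagents that add atoms: none
Why: Homogeneous hydrogenation with RhCl(PPh3)3 should take the cis-disubstituted C6=C7 bond of the cross-conjugated dienone and spare the trisubstituted C9=C10 and the C1=C2 bond of the linear dienone, as in the selective hydrogenation of the 1,2-double bond of steroidal 1,4-dien-3-ones and 1,4,6-trien-3-ones.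

Step 9
Reactants: 14 (R)-2-hydroxy-2-methylbutanoic acid
Product: 15 methyl (R)-2-hydroxy-2-methylbutanoate
Conditions: MeI, K2CO3, DMF, rt
Reagents that add atoms: iodomethane, CI
Why: O-Alkylation of the carboxylate (esterification) does not touch the tertiary alcohol or the stereocentre.

Step 10
Reactants: 15 methyl (R)-2-hydroxy-2-methylbutanoate
Product: 16 methyl (R)-2-methyl-2-[(triethylsilyl)oxy]butanoate
Conditions: Et3SiOTf, 2,6-lutidine, CH2Cl2, 0 °C
Reagents that add atoms: triethylsilyl trifluoromethanesulfonate, CC[Si](CC)(CC)OS(=O)(=O)C(F)(F)F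
Why: Silylation of a hindered tertiary alcohol with a silyl triflate gives an ether that survives the later hydride and base steps and is removed by fluoride at the end.

Step 11
Reactants: 16 methyl (R)-2-methyl-2-[(triethylsilyl)oxy]butanoate
Product: 17 (R)-2-methyl-2-[(triethylsilyl)oxy]butanal
Conditions: i-Bu2AlH (1.1 equiv), CH2Cl2, −78 °C; aqueous potassium sodium tartrate
Reagents that add atoms: none
Why: Partial reduction of an ester: at −78 °C the aluminium hemiacetal of the α-silyloxy ester persists until work-up, so the aldehyde is obtained, and the quaternary α-carbon cannot epimerise.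

Step 12
Reactants: 17 (R)-2-methyl-2-[(triethylsilyl)oxy]butanal; 18 ethyl (E)-4-(diethoxyphosphoryl)but-2-enoate
Product: 20 ethyl (R,2E,4E)-6-methyl-6-[(triethylsilyl)oxy]octa-2,4-dienoate, via lithiated phosphonate 19 (not isolated)
Conditions: LiN(SiMe3)2, THF, −78 to 0 °C
Reagents that add atoms: none
Why: Vinylogous Horner–Wadsworth–Emmons olefination with a stabilised phosphonate anion should form the new C4'=C5' bond E and keep the C2'=C3' bond E.

Step 13
Reactants: 20 ethyl (R,2E,4E)-6-methyl-6-[(triethylsilyl)oxy]octa-2,4-dienoate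
Product: 21 (R,2E,4E)-6-methyl-6-[(triethylsilyl)oxy]octa-2,4-dienoic acid
Conditions: LiOH, THF–MeOH–H2O, rt; then dilute HCl to pH 4, 0 °C
Reagents that add atoms: lithium hydroxide, [Li+].[OH-]
Why: Saponification is safe here because the dienoate has no γ-hydrogen that would allow deconjugation and the tertiary silyl ether is stable to hydroxide.

Step 14
Reactants: 13 (4aR,5R,6S)-6-hydroxy-4a,5-dimethyl-4,4a,5,6-tetrahydronaphthalen-2(3H)-one; 21 (R,2E,4E)-6-methyl-6-[(triethylsilyl)oxy]octa-2,4-dienoic acid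
Product: 23 (1R,2S,8aR)-1,8a-dimethyl-6-oxo-1,2,6,7,8,8a-hexahydronaphthalen-2-yl (R,2E,4E)-6-methyl-6-[(triethylsilyl)oxy]octa-2,4-dienoate, via mixed anhydride 22 (not isolated)
Conditions: 2,4,6-trichlorobenzoyl chloride, Et3N, toluene, rt; then 13, DMAP, rt
Reagents that add atoms: none
Why: Yamaguchi esterification through the mixed anhydride acylates the hindered allylic C3 alcohol with retention at C3, the tertiary alcohol of the acid being masked.

Step 15
Reactants: 23 (1R,2S,8aR)-1,8a-dimethyl-6-oxo-1,2,6,7,8,8a-hexahydronaphthalen-2-yl (R,2E,4E)-6-methyl-6-[(triethylsilyl)oxy]octa-2,4-dienoate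
Product: 25 (1R,2S,7R,8aR)-7-hydroxy-1,8a-dimethyl-6-oxo-1,2,6,7,8,8a-hexahydronaphthalen-2-yl (R,2E,4E)-6-methyl-6-[(triethylsilyl)oxy]octa-2,4-dienoate, via sodium enolate 24 (not isolated)
Conditions: NaN(SiMe3)2, THF, −78 °C; then 2-(benzenesulfonyl)-3-phenyloxaziridine, −78 °C; AcOH quench
Reagents that add atoms: 2-(benzenesulfonyl)-3-phenyloxaziridine, O=S(=O)(N1OC1c1ccccc1)c1ccccc1
Why: Kinetic deprotonation at C7, the only sp3 α-carbon of the C8 ketone, and oxygen transfer from the N-sulfonyloxaziridine to the enolate face opposite to the angular C5 methyl (enolate α-hydroxylation) should give the C7 alcohol trans to that methyl; the dienoate has no acidic hydrogen.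

Step 16
Reactants: 25 (1R,2S,7R,8aR)-7-hydroxy-1,8a-dimethyl-6-oxo-1,2,6,7,8,8a-hexahydronaphthalen-2-yl (R,2E,4E)-6-methyl-6-[(triethylsilyl)oxy]octa-2,4-dienoate
Product: 26 (1R,2S,7R,8aR)-7-hydroxy-1,8a-dimethyl-6-oxo-1,2,6,7,8,8a-hexahydronaphthalen-2-yl (R,2E,4E)-6-hydroxy-6-methylocta-2,4-dienoate (CNP0260852.1)
Conditions: HF·pyridine, pyridine, THF, 0 °C
Reagents that add atoms: none
Why: Fluoride cleavage of the triethylsilyl ether under buffered conditions should leave the α-ketol, the ester and the dienone intact.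

**Compound list**

1 | pent-1-en-3-one | CCC(=O)C=C | starting material
2 | (Z)-triisopropyl(penta-1,3-dien-3-yloxy)silane | C/C=C(\O[Si](C(C)C)(C(C)C)C(C)C)C=C | intermediate
3 | 2-methoxy-5-methylcyclohexa-2,5-diene-1,4-dione | COC1=CC(=O)C(C)=CC1=O | starting material
4 | (4aR,5S,8aS)-2-methoxy-4a,5-dimethyl-6-[(triisopropylsilyl)oxy]-4a,5,8,8a-tetrahydronaphthalene-1,4-dione (cis-fused; secondary methyl trans to angular methyl) | CC(C)[Si](C(C)C)(C(C)C)OC1=CC[C@@H]2C(=O)C(OC)=CC(=O)[C@]2(C)[C@@H]1C | intermediate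
5 | potassium enolate of 4 (not isolated) | CC(C)[Si](C(C)C)(C(C)C)OC1=CCC2=C(O[K])C(OC)=CC(=O)[C@]2(C)[C@@H]1C | intermediate
6 | (8S,8aR)-3-methoxy-8,8a-dimethyl-1-oxo-7-[(triisopropylsilyl)oxy]-1,5,8,8a-tetrahydronaphthalen-4-yl trifluoromethanesulfonate | CC(C)[Si](C(C)C)(C(C)C)OC1=CCC2=C(OS(=O)(=O)C(F)(F)F)C(OC)=CC(=O)[C@]2(C)[C@@H]1C | intermediate
7 | (8S,8aR)-3-methoxy-8,8a-dimethyl-7-[(triisopropylsilyl)oxy]-8,8a-dihydronaphthalen-1(5H)-one | CC(C)[Si](C(C)C)(C(C)C)OC1=CCC2=CC(OC)=CC(=O)[C@]2(C)[C@@H]1C | intermediate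
8 | (8S,8aR)-3-methoxy-8,8a-dimethyl-8,8a-dihydronaphthalene-1,7-dione | O=C1C=CC2=CC(OC)=CC(=O)[C@]2(C)[C@@H]1C | intermediate
9 | lithium enolate of 8 (not isolated) | [Li]OC=1C=CC2=CC(OC)=CC(=O)[C@]2(C)C=1C | intermediate
10 | (8R,8aR)-3-methoxy-8,8a-dimethyl-8,8a-dihydronaphthalene-1,7-dione (methyl groups cis) | O=C1C=CC2=CC(OC)=CC(=O)[C@]2(C)[C@H]1C | intermediate
11 | (7S,8R,8aR)-3-methoxy-8,8a-dimethyl-1,7,8,8a-tetrahydronaphthalene-1,7-diol (C1 carbinol epimers; not isolated) | O[C@H]1C=CC2=CC(OC)=CC(O)[C@]2(C)[C@H]1C | intermediate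
12 | (4aR,5R,6S)-6-hydroxy-4a,5-dimethyl-5,6-dihydronaphthalen-2(4aH)-one | O[C@H]1C=CC2=CC(=O)C=C[C@]2(C)[C@H]1C | intermediate
13 | (4aR,5R,6S)-6-hydroxy-4a,5-dimethyl-4,4a,5,6-tetrahydronaphthalen-2(3H)-one | O[C@H]1C=CC2=CC(=O)CC[C@]2(C)[C@H]1C | intermediate
14 | (R)-2-hydroxy-2-methylbutanoic acid | CC[C@@](C)(O)C(=O)O | starting material
15 | methyl (R)-2-hydroxy-2-methylbutanoate | CC[C@@](C)(O)C(=O)OC | intermediate
16 | methyl (R)-2-methyl-2-[(triethylsilyl)oxy]butanoate | CC[C@@](C)(O[Si](CC)(CC)CC)C(=O)OC | intermediate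
17 | (R)-2-methyl-2-[(triethylsilyl)oxy]butanal | CC[C@@](C)(O[Si](CC)(CC)CC)C=O | intermediate
18 | ethyl (E)-4-(diethoxyphosphoryl)but-2-enoate | CCOC(=O)/C=C/CP(=O)(OCC)OCC | starting material
19 | lithium salt of 18, deprotonated at C4 (not isolated) | [Li+].CCOC(=O)/C=C/[CH-]P(=O)(OCC)OCC | intermediate
20 | ethyl (R,2E,4E)-6-methyl-6-[(triethylsilyl)oxy]octa-2,4-dienoate | CC[C@@](C)(O[Si](CC)(CC)CC)/C=C/C=C/C(=O)OCC | intermediate
21 | (R,2E,4E)-6-methyl-6-[(triethylsilyl)oxy]octa-2,4-dienoic acid | CC[C@@](C)(O[Si](CC)(CC)CC)/C=C/C=C/C(=O)O | intermediate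
22 | mixed anhydride of 21 and 2,4,6-trichlorobenzoic acid (not isolated) | CC[C@@](C)(O[Si](CC)(CC)CC)/C=C/C=C/C(=O)OC(=O)c1c(Cl)cc(Cl)cc1Cl | intermediate
23 | (1R,2S,8aR)-1,8a-dimethyl-6-oxo-1,2,6,7,8,8a-hexahydronaphthalen-2-yl (R,2E,4E)-6-methyl-6-[(triethylsilyl)oxy]octa-2,4-dienoate | CC[C@@](C)(O[Si](CC)(CC)CC)/C=C/C=C/C(=O)O[C@H]1C=CC2=CC(=O)CC[C@]2(C)[C@H]1C | intermediate
24 | sodium enolate of 23 at C7–C8 (not isolated) | CC[C@@](C)(O[Si](CC)(CC)CC)/C=C/C=C/C(=O)O[C@H]1C=CC2=CC(O[Na])=CC[C@]2(C)[C@H]1C | intermediate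
25 | (1R,2S,7R,8aR)-7-hydroxy-1,8a-dimethyl-6-oxo-1,2,6,7,8,8a-hexahydronaphthalen-2-yl (R,2E,4E)-6-methyl-6-[(triethylsilyl)oxy]octa-2,4-dienoate | CC[C@@](C)(O[Si](CC)(CC)CC)/C=C/C=C/C(=O)O[C@H]1C=CC2=CC(=O)[C@H](O)C[C@]2(C)[C@H]1C | intermediate
26 | (1R,2S,7R,8aR)-7-hydroxy-1,8a-dimethyl-6-oxo-1,2,6,7,8,8a-hexahydronaphthalen-2-yl (R,2E,4E)-6-hydroxy-6-methylocta-2,4-dienoate | CC[C@@](C)(O)/C=C/C=C/C(=O)O[C@H]1C=CC2=CC(=O)[C@H](O)C[C@]2(C)[C@H]1C | target

**Step count**

Total: 16 steps. Longest linear sequence: 11 steps (steps 1–8 and 14–16, from 1 to 26); the side chain takes 5 steps (9–13) before the union in step 14.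

**Steps most likely to fail, with fallbacks**

Step 2. The bond between the two methyl-bearing carbons C4 and C5 may form too slowly, so that the quinone decomposes, the diene only adds in a Mukaiyama–Michael sense without ring closure, or regio- and enantiocontrol erode. The fallback sets out from 3 and uses the unhindered diene 2-(triisopropylsilyloxy)buta-1,3-diene F1 under the catalyst of step 2, which should give the C4-unsubstituted cis-fused adduct F2. Deprotonation at C10 gives the potassium enolate F3, which is triflated with PhNTf2 to the enol triflate F4. Palladium-catalysed formate reduction gives the dienone silyl enol ether F5, and Saegusa–Ito oxidation the enone F6. LiN(i-Pr)2 then forms the lithium enolate F7, and methylation with MeI, which should enter anti to the angular methyl, gives 8, where the route is rejoined before the C4 correction of step 6.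

Step 6. The protonation may discriminate poorly between the two faces, may occur on oxygen and be followed by slow equilibrating ketonisation, or the amide may add to the extended dienedione. The fallback sets out from 7: HF·pyridine cleaves the silyl enol ether to the saturated C3 ketone F8. Catalytic DBU equilibrates C4 through the enol, and the chair-like ring A should favour the epimer F9, with an equatorial C4 methyl cis to the axial C5 methyl. Dehydrogenation with 2-iodoxybenzoic acid, possible only toward C2–C1 because C5 is quaternary, then gives 10, where the route is rejoined.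

Step 8. Hydrogen may also add to C1=C2, possibly assisted by the neighbouring hydroxyl group, or the hydrogenation may stall on the hindered dienone. The fallback sets out from 12 and avoids hydrogenation: Yamaguchi esterification with 21 (through 22) gives the trienone ester F10. Hydrogen-atom transfer from PhSiH3 to C6, catalysed by tris(2,2,6,6-tetramethylheptane-3,5-dionato)manganese, Mn(dpm)3, under O2, followed by oxygenation at C7 anti to the angular methyl, gives the hydroperoxide F11. P(OEt)3 reduces it to 25, where the route is rejoined.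

**Further compounds**

F1 | step 2 | 2-(triisopropylsilyloxy)buta-1,3-diene | C=CC(=C)O[Si](C(C)C)(C(C)C)C(C)C
F2 | step 2 | (4aR,8aS)-2-methoxy-4a-methyl-6-[(triisopropylsilyl)oxy]-4a,5,8,8a-tetrahydronaphthalene-1,4-dione | CC(C)[Si](C(C)C)(C(C)C)OC1=CC[C@@H]2C(=O)C(OC)=CC(=O)[C@]2(C)C1
F3 | step 2 | potassium enolate of F2 | CC(C)[Si](C(C)C)(C(C)C)OC1=CCC2=C(O[K])C(OC)=CC(=O)[C@]2(C)C1
F4 | step 2 | (R)-3-methoxy-8a-methyl-1-oxo-7-[(triisopropylsilyl)oxy]-1,5,8,8a-tetrahydronaphthalen-4-yl trifluoromethanesulfonate | CC(C)[Si](C(C)C)(C(C)C)OC1=CCC2=C(OS(=O)(=O)C(F)(F)F)C(OC)=CC(=O)[C@]2(C)C1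
F5 | step 2 | (R)-3-methoxy-8a-methyl-7-[(triisopropylsilyl)oxy]-8,8a-dihydronaphthalen-1(5H)-one | CC(C)[Si](C(C)C)(C(C)C)OC1=CCC2=CC(OC)=CC(=O)[C@]2(C)C1
F6 | step 2 | (R)-3-methoxy-8a-methyl-8,8a-dihydronaphthalene-1,7-dione | O=C1C=CC2=CC(OC)=CC(=O)[C@]2(C)C1
F7 | step 2 | lithium enolate of F6 | [Li]OC=1C=CC2=CC(OC)=CC(=O)[C@]2(C)C=1
F8 | step 6 | (8S,8aR)-3-methoxy-8,8a-dimethyl-5,6,8,8a-tetrahydronaphthalene-1,7-dione | O=C1CCC2=CC(OC)=CC(=O)[C@]2(C)[C@@H]1C
F9 | step 6 | (8R,8aR)-3-methoxy-8,8a-dimethyl-5,6,8,8a-tetrahydronaphthalene-1,7-dione | O=C1CCC2=CC(OC)=CC(=O)[C@]2(C)[C@H]1C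
F10 | step 8 | (1R,2S,8aR)-1,8a-dimethyl-6-oxo-1,2,6,8a-tetrahydronaphthalen-2-yl (R,2E,4E)-6-methyl-6-[(triethylsilyl)oxy]octa-2,4-dienoate | CC[C@@](C)(O[Si](CC)(CC)CC)/C=C/C=C/C(=O)O[C@H]1C=CC2=CC(=O)C=C[C@]2(C)[C@H]1C
F11 | step 8 | (1R,2S,7R,8aR)-7-hydroperoxy-1,8a-dimethyl-6-oxo-1,2,6,7,8,8a-hexahydronaphthalen-2-yl (R,2E,4E)-6-methyl-6-[(triethylsilyl)oxy]octa-2,4-dienoate | CC[C@@](C)(O[Si](CC)(CC)CC)/C=C/C=C/C(=O)O[C@H]1C=CC2=CC(=O)[C@H](OO)C[C@]2(C)[C@H]1C
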